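## Structural features

The target is a (2S)-flavanone. Aromatic ring A and the dihydropyranone ring C share the C4a–C8a bond, and the 3-hydroxy-4-methoxyphenyl ring B is attached at C2. Ring A is a fully differentiated phloroglucinol: O1 on C8a, a prenyl group on C8, a methyl ether on C7, the only aromatic hydrogen on C6, and a free hydroxyl on C5 that is hydrogen-bonded to the C4 carbonyl. C2 is the only stereocentre, so no neighbouring centre can relay or protect it. It is benzylic, carries O1 and lies β to the C4 ketone, so base opens ring C by retro-oxa-Michael reaction to the chalcone. The para-methoxy group of ring B also makes the C2–O1 bond sensitive to strong acid. The trisubstituted prenyl alkene (acid, electrophiles, hydrogenation, oxidants) and the free phenols are the other fragile groups. The real difficulty is the regiochemistry of ring A (8- versus 6-prenyl, 7-O- versus 5-O-methyl) combined with keeping C2 configurationally intact. The key step uses the alternating oxygenation of C5, C7 and C8a, which marks ring A as a folded tetraketide. Once O1 is tied to C2 in ring C, the enol-ether carbon C4a of the unit O1–C8a=C4a–C4=O is the nucleophile that closes the C4a–C5 bond, and a prenyl group placed on the chain carbon C8 cannot end up on C6.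

## Logic of the disconnections

**19 to 18 (O3'–Si).** The last bond cut is the silyl ether on ring B. The ring B phenol and the C7 phenol are both unchelated, so the former must stay masked until the latter is methylated. The forward step must be a non-basic desilylation, because free base would open ring C of 19 and racemise C2.

**18 to 17 (O7–CH3).** The methyl ether is cut because the ring-forming step delivers both ring A oxygens as hydroxyls. The chelated 5-OH is far less acidic than the 7-OH, so the differentiation is built into the structure. The forward step must be a neutral mono-alkylation that avoids base and avoids hazardous diazo reagents.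

**17 to 13 (C4a–C5, ring A).** Cutting the aryl–carbonyl-derived bond C4a–C5 unravels ring A into a chain: C8 with its prenyl group, C7 and C5 as a masked β-keto acid (dioxinone), attached to a preformed dihydropyranone that already holds O1, C2 and ring B. The whole regiochemical problem of ring A disappears. The forward step must make an acylketene acylate C4a in preference to every other available nucleophile and to itself.

**13 to 11 (O1–C8a).** The enol-ether bond of the dihydropyranone is cut to give a δ-silyloxy β-diketone. Ring C becomes an open chain whose only stereocentre is a protected benzylic carbinol. The forward step must be a cyclodehydration mild enough not to ionise the para-methoxybenzylic C–O bond or protonate the prenyl alkene.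

**11 to 4 + 10 (C4–C4a).** The diketone is cut between C4 and C4a, giving a methyl ketone carrying the dioxinone and the prenyl group (4) and an enantiopure β-silyloxy acyl donor (10). This splits the molecule into two fragments of similar size, and the stereocentre travels in the electrophile. The forward step must be a Claisen acylation at the terminal carbon of a dianion that does not enolise 10.

**4 to 3 to 1 + 2 (C8–C8a, then C8–C1'').** Both carbon substituents on C8 are removed in turn, the acetyl group first and then the prenyl group, leading back to the commercial dioxinone 1 and bromide 2. The forward steps must react at the exocyclic γ-carbon of the dienolate, not at the ring α-carbon, and must stop at mono-substitution.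

**10 to 9 to 8 to 6 + 7, and 6 to 5 (O–Si, C2–H, C2–C3, O–Si).** The silyl ether of 10 is cut to carbinol 9, and the C2–H bond of 9 is cut to aryl ketone 8, so the stereocentre comes from a catalytic asymmetric reduction of predictable sense. Cutting C2–C3 of 8 gives aryl ester 6 and acetamide 7, and 6 is the silyl ether of commercial 5. The forward steps are a crossed Claisen condensation that tolerates the aryl silyl ether and a reduction that distinguishes the two faces of an aryl ketone.

## Other disconnections considered

**Alternative 1:** The cut is C3–C4 plus O1–C2, which splits ring C into a ring A one-carbon unit and a ring B styrene. In the forward direction a BINOL-derived N-triflylphosphoramide would ionise acetal A2 at the acetal carbon, and styrene A3 would add to the resulting heterodiene in an inverse-demand [4+2] reaction to give the 2,4-cis-4-methoxyflavan A1.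
- In its favour: it is the most convergent option, forming two bonds, ring C and the C2 stereocentre in one catalytic operation from two flat arenes. Acid-catalysed cycloadditions of this kind belong to an established reaction class.
- Against it here: A2 is a pentasubstituted benzene in which the prenyl group must already sit between the free phenol and the methyl ether, so the 8- versus 6-prenyl problem is only moved into an arene synthesis. The doubly oxygenated heterodiene and the para-methoxy-stabilised benzylic cation from A3 favour a stepwise ion-pair pathway and re-ionisation of the C2–O1 bond of A1, both of which threaten enantiomeric purity. A1 carries C4 as a methyl ether, so a benzylic ether-to-ketone oxidation next to a prenyl group and two electron-rich rings must follow, together with two deallylations; the C4 stereocentre is made only to be destroyed.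
- Comparison: Alternative 1 is better than the chosen plan in convergence, in bonds formed per step and in precedent for its key step. The two are equal in that C2 is set by a catalyst (step 5 in the chosen plan). The chosen plan is better in ring A regiochemistry, which is fixed by the carbon chain, in delivering the correct oxidation level at C4, and in keeping C2 away from strong acid. Step counts are comparable once the preparation of A2 and the operations after the cycloaddition are included.

**Alternative 2:** The cut is C2–C3. In the forward direction Rh2(PTTL)4 (enantiomer chosen for the 2S configuration of A4) would convert diazoketone A5 into a metal carbene at C3 that inserts into one of the two enantiotopic benzylic C–H bonds of the O1 benzyl ether, giving the bis-silylated flavanone A4.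
- In its favour: A4 has the correct oxidation level at every carbon and the 7-methyl ether in place, so a single fluoride treatment should complete the synthesis. The C–H bond is doubly activated (benzylic and α to oxygen), and insertion next to an ether oxygen to form chromanones is a known reaction class.
- Against it here: a carbene from a diazoketone without a donor substituent is very reactive and discriminates poorly, so high enantioselectivity is uncertain. The O1 lone pair is closer to the carbene than the C–H bond, so attack by oxygen followed by [1,2]-benzyl migration competes, as do cyclopropanation of the prenyl alkene and addition to the electron-rich ring B. A5 needs diazo chemistry on a di-ortho-substituted benzoic acid, and ring A must again be prepared as a regio-defined pentasubstituted arene.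
- Comparison: Alternative 2 is better in the endgame (one step against two, and no selective O-methylation) and in precedent for the key step. It is equal in delivering the ketone oxidation level at C4 directly. The chosen plan is better in stereochemical security, because C2 comes from a ketone reduction of predictable sense and the key step has no stereochemical task, and in avoiding diazo compounds. Overall step counts are expected to be similar.

**Alternative 3:** The cut is O1–C8a. In the forward direction CuI, a phenanthroline ligand and Cs2CO3 would make the C2 hydroxyl of anti-diol A7 displace the ring A bromide, giving cis-flavan-4-ol A6.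
- In its favour: bond formation at the arene does not touch C2, which can be set beforehand by dependable carbonyl chemistry. The reaction is a well-precedented intramolecular Ullmann etherification. The C4 hydroxyl cannot compete because it would close a four-membered ring. The 7-methyl ether is present from the start.
- Against it here: the bromide is flanked by the prenyl group and the benzylic carbon on a very electron-rich ring, the least favourable case for a copper-mediated arylation. The C4 carbinol on a trioxygenated ring is prone to ionisation and elimination under hot basic conditions. Oxidation at C4 and acidic removal of two methoxymethyl ethers must follow in the presence of the prenyl group and the acid-labile C2–O1 bond. The second stereocentre of A7 is built only to be erased, and the bromoarene is itself a multistep regiochemical problem.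
- Comparison: Alternative 3 is better in precedent for the key step and in needing no selective O-methylation. It is equal to the chosen plan in keeping C2 remote from the ring-forming event and in endgame length (two steps each). The chosen plan is better in ring A regiochemistry, in avoiding a hindered coupling, and in delivering C4 at the ketone level.

Key step: step 9

**Remarks on the chemistry**

- The ring B phenol is carried as its triisopropylsilyl ether, not the tert-butyldimethylsilyl ether, because the aryl silyl ether must survive three enolate steps and liberated methoxide.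
- The side-chain carbon that becomes C8 is carried as a mixture of epimers from 4 to 13, since it ends up aromatic.
- The connectivity and the (2S) descriptor of 13 and 17 were checked atom by atom against 19 and need no correction.
- C4a is not the only carbon six atoms from the ketene carbon: C2'' of the prenyl alkene is too, and this is treated as a competing pathway in step 9.
- The 7-O-methylation uses a Mitsunobu reaction to avoid both base and diazo reagents.

## Route

Step 1
Reactants: 1 2,2,6-trimethyl-4H-1,3-dioxin-4-one; 2 1-bromo-3-methylbut-2-ene (prenyl bromide)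
Product: 3 2,2-dimethyl-6-(4-methylpent-3-en-1-yl)-4H-1,3-dioxin-4-one
Conditions: 1 (1.5 equiv), LiN(iPr)2, THF–DMPU, −78 °C; then 2, −78 → −30 °C
Reagents that add atoms: none
Why: Vinylogous (γ) alkylation of the lithium dienolate of 1, which reacts with allylic halides at the exocyclic carbon in the presence of a polar cosolvent. The excess of inexpensive dienolate should limit dialkylation, and DMPU replaces the more hazardous HMPA.

Step 2
Reactants: 3 2,2-dimethyl-6-(4-methylpent-3-en-1-yl)-4H-1,3-dioxin-4-one
Product: 4 3-(2,2-dimethyl-4-oxo-4H-1,3-dioxin-6-yl)-6-methylhept-5-en-2-one (racemic)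
Conditions: 3 (2 equiv), LiN(SiMe3)2 (2 equiv), THF, −78 °C; AcCl (1 equiv); aq NH4Cl (excess 3 recovered)
Reagents that add atoms: acetyl chloride, CC(Cl)=O
Why: C-Acylation of a dioxinone lithium dienolate at the γ-carbon with an acid chloride, the standard entry to keto-dioxinones. The second equivalent of dienolate deprotonates the more acidic product and is recovered as 3 on work-up.

Step 3
Reactants: 5 methyl 3-hydroxy-4-methoxybenzoate
Product: 6 methyl 4-methoxy-3-(triisopropylsilyloxy)benzoate
Conditions: iPr3SiCl, imidazole, DMF, rt
Reagents that add atoms: chlorotriisopropylsilane, CC(C)[Si](Cl)(C(C)C)C(C)C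
Why: Routine imidazole-promoted silylation of a phenol. The triisopropylsilyl ether is chosen because it resists alkoxides and amide bases far better than smaller aryl silyl ethers.

Step 4
Reactants: 6 methyl 4-methoxy-3-(triisopropylsilyloxy)benzoate; 7 N-methoxy-N-methylacetamide
Product: 8 N-methoxy-3-[4-methoxy-3-(triisopropylsilyloxy)phenyl]-N-methyl-3-oxopropanamide
Conditions: 7 (2.2 equiv), LiN(iPr)2 (2.2 equiv), THF, −78 °C; then 6, −78 → −20 °C; AcOH
Reagents that add atoms: none
Why: Crossed Claisen condensation of an amide lithium enolate with a non-enolisable aryl ester. Two equivalents of enolate are used because the β-keto amide product is deprotonated as it forms, and the low temperature protects the enolate and the aryl silyl ether.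

Step 5
Reactants: 8 N-methoxy-3-[4-methoxy-3-(triisopropylsilyloxy)phenyl]-N-methyl-3-oxopropanamide
Product: 9 (3S)-3-hydroxy-N-methoxy-3-[4-methoxy-3-(triisopropylsilyloxy)phenyl]-N-methylpropanamide
Conditions: RuCl(p-cymene)[(S,S)-TsDPEN] (1 mol %), HCO2H–Et3N (5:2), CH2Cl2, 30 °C
Reagents that add atoms: none
Why: Noyori asymmetric transfer hydrogenation of an aryl ketone; β-aryl β-keto amides are an established substrate class. With the (S,S)-ligand the hydride is delivered to the Re face of the aryl ketone, as for simple aryl alkyl ketones, which gives the (S)-carbinol that becomes C2.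

Step 6
Reactants: 9 (3S)-3-hydroxy-N-methoxy-3-[4-methoxy-3-(triisopropylsilyloxy)phenyl]-N-methylpropanamide
Product: 10 (3S)-N-methoxy-3-[4-methoxy-3-(triisopropylsilyloxy)phenyl]-N-methyl-3-(triethylsilyloxy)propanamide
Conditions: Et3SiCl, imidazole, CH2Cl2, 0 °C → rt
Reagents that add atoms: chlorotriethylsilane, CC[Si](Cl)(CC)CC
Why: Standard silylation of a secondary alcohol. The triethylsilyl ether masks the hydroxyl during the dianion step and is later removed by mild acid that leaves the aryl triisopropylsilyl ether untouched.

Step 7
Reactants: 4 3-(2,2-dimethyl-4-oxo-4H-1,3-dioxin-6-yl)-6-methylhept-5-en-2-one; 10 (3S)-N-methoxy-3-[4-methoxy-3-(triisopropylsilyloxy)phenyl]-N-methyl-3-(triethylsilyloxy)propanamide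
Product: 11 (1S)-6-(2,2-dimethyl-4-oxo-4H-1,3-dioxin-6-yl)-1-[4-methoxy-3-(triisopropylsilyloxy)phenyl]-9-methyl-1-(triethylsilyloxy)dec-8-ene-3,5-dione (both C6 epimers, keto–enol mixture)
Conditions: 4 (1.2 equiv), LiN(iPr)2 (2.5 equiv), THF, −78 °C; then 10, −78 → −40 °C; AcOH
Reagents that add atoms: none
Why: Claisen acylation of a keto-dioxinone dianion at its terminal methyl carbon with a Weinreb amide, the established route to diketo-dioxinones. The chelated tetrahedral intermediate prevents over-addition and allows near-equimolar use of 10; no bond to the stereocentre is touched.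

Step 8
Reactants: 11 (1S)-6-(2,2-dimethyl-4-oxo-4H-1,3-dioxin-6-yl)-1-[4-methoxy-3-(triisopropylsilyloxy)phenyl]-9-methyl-1-(triethylsilyloxy)dec-8-ene-3,5-dione
Product: 13 (2S)-6-[1-(2,2-dimethyl-4-oxo-4H-1,3-dioxin-6-yl)-4-methylpent-3-en-1-yl]-2-[4-methoxy-3-(triisopropylsilyloxy)phenyl]-2,3-dihydro-4H-pyran-4-one (both epimers at the side-chain carbon), via hydroxy diketone 12 (not isolated)
Conditions: CF3CO2H (5 equiv), CH2Cl2, H2O (2 equiv), 0 °C; aq NaHCO3
Reagents that add atoms: none
Why: Acidic removal of the triethylsilyl group followed by cyclodehydration of the δ-hydroxy β-diketone, the usual route to 2,3-dihydro-4H-pyran-4-ones. The hydroxyl can reach only the distal carbonyl (six-membered ring) and the C2–O bond is not broken, so the configuration is retained. The short exposure at 0 °C is meant to spare the para-methoxybenzylic centre, the prenyl alkene, the dioxinone and the aryl silyl ether.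

Step 9
Reactants: 13 (2S)-6-[1-(2,2-dimethyl-4-oxo-4H-1,3-dioxin-6-yl)-4-methylpent-3-en-1-yl]-2-[4-methoxy-3-(triisopropylsilyloxy)phenyl]-2,3-dihydro-4H-pyran-4-one
Product: 17 (2S)-5,7-dihydroxy-2-[4-methoxy-3-(triisopropylsilyloxy)phenyl]-8-(3-methylbut-2-en-1-yl)-2,3-dihydro-4H-chromen-4-one, via acylketene 14 (not isolated), via dienylketene 15 (not isolated), via cyclohexadienone 16 (not isolated)
Conditions: PhMe (0.005 M), 4 Å MS, 110 °C
Reagents that add atoms: none
Why: Proposed new method: thermal retro-[4+2] cleavage of the dioxinone, the established way to acylketenes, should release acetone and acylketene 14, whose ketene carbon C5 lies six atoms from the nucleophilic α-carbon C4a of the vinylogous ester O1–C8a=C4a–C4=O. Tautomerisation of the C7 ketone towards the doubly activated C8–H gives dienylketene 15, in which C4a=C8a, C8=C7 and C6=C5 form a hexatriene that can close by thermal disrotatory six-electron electrocyclisation to dienone 16; the same bond would result from direct 6-(enolendo)-exo-dig attack of C4a on the ketene carbon followed by loss of the C8 proton. Enolisation of 16 (C4a–H to O5) gives the aromatic ring A of 17, which should make the sequence irreversible. The closest known reactions are the thermolysis of keto-dioxinones with cyclo-aromatisation to resorcylates and the electrocyclisation of dienylketenes to phenols in benzannulation chemistry; their combination on a dihydropyranone enol ether has no direct precedent. Ring A is the only ring closed (a six-membered carbocycle, by the mode just described), no stereocentre is created, the two C8 epimers of 13 converge because C8 becomes aromatic, and C2 takes no part in these neutral thermal events. The selectivity required is C-acylation at C4a in preference to O-acylation, to attack by the prenyl alkene and to intermolecular capture of the ketene. Pyranone formation by O-acylation is excluded because the oxygen on C8a is already the ring C ether O1, and cycloaddition of the acylketene across C4a=C8a or across the prenyl alkene would require a four-membered ring or a bridgehead double bond. Dimerisation, acylation of the phenols of 17 and hydrolysis are to be suppressed by high dilution, molecular sieves and an aprotic solvent.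

Step 10
Reactants: 17 (2S)-5,7-dihydroxy-2-[4-methoxy-3-(triisopropylsilyloxy)phenyl]-8-(3-methylbut-2-en-1-yl)-2,3-dihydro-4H-chromen-4-one
Product: 18 (2S)-5-hydroxy-7-methoxy-2-[4-methoxy-3-(triisopropylsilyloxy)phenyl]-8-(3-methylbut-2-en-1-yl)-2,3-dihydro-4H-chromen-4-one
Conditions: MeOH (1.1 equiv), PPh3, DIAD, THF, 0 °C → rt
Reagents that add atoms: methanol, CO
Why: Mitsunobu O-methylation, which alkylates the most acidic phenol. The 7-OH, para to the carbonyl, is much more acidic than the chelated 5-OH, and the ring B phenol is silylated, so mono-methylation at O7 is expected under neutral conditions that cannot open ring C.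

Step 11
Reactants: 18 (2S)-5-hydroxy-7-methoxy-2-[4-methoxy-3-(triisopropylsilyloxy)phenyl]-8-(3-methylbut-2-en-1-yl)-2,3-dihydro-4H-chromen-4-one
Product: 19 (2S)-5-hydroxy-2-(3-hydroxy-4-methoxyphenyl)-7-methoxy-8-(3-methylbut-2-en-1-yl)-2,3-dihydro-4H-chromen-4-one (target, CNP0228678.1)
Conditions: Bu4NF–AcOH (1:1), THF, 0 °C
Reagents that add atoms: none
Why: Fluoride cleavage of an aryl silyl ether. The acetic acid buffer keeps the medium non-basic, so retro-oxa-Michael opening of the flavanone and loss of the C2 configuration are not expected, and the prenyl group is inert.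

## Compound list

1 | 2,2,6-trimethyl-4H-1,3-dioxin-4-one | CC1=CC(=O)OC(C)(C)O1 | starting material
2 | 1-bromo-3-methylbut-2-ene (prenyl bromide) | CC(C)=CCBr | starting material
3 | 2,2-dimethyl-6-(4-methylpent-3-en-1-yl)-4H-1,3-dioxin-4-one | CC(C)=CCCC1=CC(=O)OC(C)(C)O1 | intermediate
4 | 3-(2,2-dimethyl-4-oxo-4H-1,3-dioxin-6-yl)-6-methylhept-5-en-2-one (racemic) | CC(=O)C(CC=C(C)C)C1=CC(=O)OC(C)(C)O1 | intermediate
5 | methyl 3-hydroxy-4-methoxybenzoate | COC(=O)c1ccc(OC)c(O)c1 | starting material
6 | methyl 4-methoxy-3-(triisopropylsilyloxy)benzoate | COC(=O)c1ccc(OC)c(O[Si](C(C)C)(C(C)C)C(C)C)c1 | intermediate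
7 | N-methoxy-N-methylacetamide | CC(=O)N(C)OC | starting material
8 | N-methoxy-3-[4-methoxy-3-(triisopropylsilyloxy)phenyl]-N-methyl-3-oxopropanamide | COc1ccc(C(=O)CC(=O)N(C)OC)cc1O[Si](C(C)C)(C(C)C)C(C)C | intermediate
9 | (3S)-3-hydroxy-N-methoxy-3-[4-methoxy-3-(triisopropylsilyloxy)phenyl]-N-methylpropanamide | COc1ccc([C@@H](O)CC(=O)N(C)OC)cc1O[Si](C(C)C)(C(C)C)C(C)C | intermediate
10 | (3S)-N-methoxy-3-[4-methoxy-3-(triisopropylsilyloxy)phenyl]-N-methyl-3-(triethylsilyloxy)propanamide | COc1ccc([C@@H](O[Si](CC)(CC)CC)CC(=O)N(C)OC)cc1O[Si](C(C)C)(C(C)C)C(C)C | intermediate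
11 | (1S)-6-(2,2-dimethyl-4-oxo-4H-1,3-dioxin-6-yl)-1-[4-methoxy-3-(triisopropylsilyloxy)phenyl]-9-methyl-1-(triethylsilyloxy)dec-8-ene-3,5-dione (both C6 epimers) | COc1ccc([C@@H](O[Si](CC)(CC)CC)CC(=O)CC(=O)C(CC=C(C)C)C2=CC(=O)OC(C)(C)O2)cc1O[Si](C(C)C)(C(C)C)C(C)C | intermediate
12 | (1S)-6-(2,2-dimethyl-4-oxo-4H-1,3-dioxin-6-yl)-1-hydroxy-1-[4-methoxy-3-(triisopropylsilyloxy)phenyl]-9-methyldec-8-ene-3,5-dione (not isolated) | COc1ccc([C@@H](O)CC(=O)CC(=O)C(CC=C(C)C)C2=CC(=O)OC(C)(C)O2)cc1O[Si](C(C)C)(C(C)C)C(C)C | intermediate
13 | (2S)-6-[1-(2,2-dimethyl-4-oxo-4H-1,3-dioxin-6-yl)-4-methylpent-3-en-1-yl]-2-[4-methoxy-3-(triisopropylsilyloxy)phenyl]-2,3-dihydro-4H-pyran-4-one (both side-chain epimers) | COc1ccc([C@@H]2CC(=O)C=C(C(CC=C(C)C)C3=CC(=O)OC(C)(C)O3)O2)cc1O[Si](C(C)C)(C(C)C)C(C)C | intermediate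
14 | 4-{(2S)-2-[4-methoxy-3-(triisopropylsilyloxy)phenyl]-4-oxo-2,3-dihydro-4H-pyran-6-yl}-7-methylocta-1,6-diene-1,3-dione (acylketene, not isolated) | COc1ccc([C@@H]2CC(=O)C=C(C(CC=C(C)C)C(=O)C=C=O)O2)cc1O[Si](C(C)C)(C(C)C)C(C)C | intermediate
15 | 3-hydroxy-4-{(2S)-2-[4-methoxy-3-(triisopropylsilyloxy)phenyl]-4-oxo-2,3-dihydro-4H-pyran-6-yl}-7-methylocta-1,3,6-trien-1-one (dienylketene, not isolated) | COc1ccc([C@@H]2CC(=O)C=C(C(CC=C(C)C)=C(O)C=C=O)O2)cc1O[Si](C(C)C)(C(C)C)C(C)C | intermediate
16 | (2S)-7-hydroxy-2-[4-methoxy-3-(triisopropylsilyloxy)phenyl]-8-(3-methylbut-2-en-1-yl)-2,3-dihydro-4aH-chromene-4,5-dione (dienone tautomer, not isolated) | COc1ccc([C@@H]2CC(=O)C3C(=O)C=C(O)C(CC=C(C)C)=C3O2)cc1O[Si](C(C)C)(C(C)C)C(C)C | intermediate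
17 | (2S)-5,7-dihydroxy-2-[4-methoxy-3-(triisopropylsilyloxy)phenyl]-8-(3-methylbut-2-en-1-yl)-2,3-dihydro-4H-chromen-4-one | COc1ccc([C@@H]2CC(=O)c3c(O)cc(O)c(CC=C(C)C)c3O2)cc1O[Si](C(C)C)(C(C)C)C(C)C | intermediate
18 | (2S)-5-hydroxy-7-methoxy-2-[4-methoxy-3-(triisopropylsilyloxy)phenyl]-8-(3-methylbut-2-en-1-yl)-2,3-dihydro-4H-chromen-4-one | COc1ccc([C@@H]2CC(=O)c3c(O)cc(OC)c(CC=C(C)C)c3O2)cc1O[Si](C(C)C)(C(C)C)C(C)C | intermediate
19 | (2S)-5-hydroxy-2-(3-hydroxy-4-methoxyphenyl)-7-methoxy-8-(3-methylbut-2-en-1-yl)-2,3-dihydro-4H-chromen-4-one | COc1ccc([C@@H]2CC(=O)c3c(O)cc(OC)c(CC=C(C)C)c3O2)cc1O | target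

## Step count and risk

Total: 11 steps. Longest linear sequence: 9 steps (steps 3 to 11, from 5); the dioxinone branch (steps 1 and 2) joins at step 7.

**Step 9 (key step, new method).** The most likely failure is diversion of acylketene 14 before C4a can attack it, because the α-carbon of a vinylogous ester is only a moderate nucleophile. The diverting processes are dimerisation, acylation of the phenols of product already formed, an ene-type closure by the prenyl alkene (its inner carbon is also six atoms from C5), and hydrolysis with decarboxylation by traces of water.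

Fallback, from 13 back to 17, with known chemistry: thermolysis of 13 in toluene at 110 °C in the presence of methanol should intercept the ketene as methyl 4-{(2S)-2-[4-methoxy-3-(triisopropylsilyloxy)phenyl]-4-oxo-2,3-dihydro-4H-pyran-6-yl}-7-methyl-3-oxooct-6-enoate F1, the standard fate of a dioxinone heated with an alcohol. Treatment of F1 with DBU in toluene (or NaOMe in MeOH if a stronger base is needed) should then effect a Dieckmann-type Claisen condensation of the C8-derived dienolate through C4a onto the ester, with loss of methanol and tautomerisation to 17. The competing aldol closure onto C4 is geometrically impossible (bridgehead alkene). The basic conditions put C2 at risk through retro-oxa-Michael opening, so the enantiomeric purity would have to be checked at 17.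

**Step 7.** The most likely failure is proton transfer instead of addition: the dianion of 4 deprotonates 10 at its α-methylene, and β-elimination of the silanolate follows. Incomplete formation of the dianion of the branched ketone 4 would add to this.

Fallback, from 10 and 4 back to 11: reduction of 10 with iBu2AlH (THF, −78 °C) should give (3S)-3-[4-methoxy-3-(triisopropylsilyloxy)phenyl]-3-(triethylsilyloxy)propanal F2. Aldol addition of the dianion of 4 to this far more electrophilic aldehyde should give (1S)-6-(2,2-dimethyl-4-oxo-4H-1,3-dioxin-6-yl)-3-hydroxy-1-[4-methoxy-3-(triisopropylsilyloxy)phenyl]-9-methyl-1-(triethylsilyloxy)dec-8-en-5-one F3 as a mixture of carbinol epimers, and Dess–Martin oxidation of F3 returns to the route at 11.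

**Step 8.** The most likely failure is ionisation of the para-methoxybenzylic C–O bond under acid. Elimination to the styryl diketone and re-closure by oxa-Michael addition would erode the enantiomeric purity, and protonation of the prenyl alkene is a second acid-driven loss.

Fallback, from 11 back to 13: buffered HF·pyridine (THF–pyridine, 0 °C) should remove the triethylsilyl group without strong acid, and hydroxy diketone 12 is expected to close to the cyclic hemiketal (6S)-2-[1-(2,2-dimethyl-4-oxo-4H-1,3-dioxin-6-yl)-4-methylpent-3-en-1-yl]-2-hydroxy-6-[4-methoxy-3-(triisopropylsilyloxy)phenyl]tetrahydro-4H-pyran-4-one F4. Activation of the hemiketal hydroxyl of F4 with (CF3CO)2O and Et3N (CH2Cl2, −20 °C) and base-mediated β-elimination should give 13 without a benzylic cation.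

**Step 1.** The most likely failure is poor site selectivity of the dienolate (ring α-carbon against exocyclic γ-carbon) together with dialkylation, because 3 is about as acidic as 1.

Fallback, from 1 back to 4, which bypasses 3 and step 2: acylation of the dienolate of 1 (LiN(SiMe3)2, then AcCl) should give the known 2,2-dimethyl-6-(2-oxopropyl)-4H-1,3-dioxin-4-one F5. C-Alkylation of its doubly activated methylene with 2 (K2CO3, acetone) then returns to the route at 4, relying on the usual carbon selectivity of 1,3-dicarbonyl-type anions towards allylic bromides.

## Further compounds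

F1 | step 9 | methyl 4-{(2S)-2-[4-methoxy-3-(triisopropylsilyloxy)phenyl]-4-oxo-2,3-dihydro-4H-pyran-6-yl}-7-methyl-3-oxooct-6-enoate | COc1ccc([C@@H]2CC(=O)C=C(C(CC=C(C)C)C(=O)CC(=O)OC)O2)cc1O[Si](C(C)C)(C(C)C)C(C)C
F2 | step 7 | (3S)-3-[4-methoxy-3-(triisopropylsilyloxy)phenyl]-3-(triethylsilyloxy)propanal | COc1ccc([C@@H](O[Si](CC)(CC)CC)CC=O)cc1O[Si](C(C)C)(C(C)C)C(C)C
F3 | step 7 | (1S)-6-(2,2-dimethyl-4-oxo-4H-1,3-dioxin-6-yl)-3-hydroxy-1-[4-methoxy-3-(triisopropylsilyloxy)phenyl]-9-methyl-1-(triethylsilyloxy)dec-8-en-5-one | COc1ccc([C@@H](O[Si](CC)(CC)CC)CC(O)CC(=O)C(CC=C(C)C)C2=CC(=O)OC(C)(C)O2)cc1O[Si](C(C)C)(C(C)C)C(C)C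
F4 | step 8 | (6S)-2-[1-(2,2-dimethyl-4-oxo-4H-1,3-dioxin-6-yl)-4-methylpent-3-en-1-yl]-2-hydroxy-6-[4-methoxy-3-(triisopropylsilyloxy)phenyl]tetrahydro-4H-pyran-4-one | COc1ccc([C@@H]2CC(=O)CC(O)(C(CC=C(C)C)C3=CC(=O)OC(C)(C)O3)O2)cc1O[Si](C(C)C)(C(C)C)C(C)C
F5 | step 1 | 2,2-dimethyl-6-(2-oxopropyl)-4H-1,3-dioxin-4-one | CC(=O)CC1=CC(=O)OC(C)(C)O1
A1 | alternative 1 | (2S,4S)-5-(allyloxy)-2-[3-(allyloxy)-4-methoxyphenyl]-4,7-dimethoxy-8-(3-methylbut-2-en-1-yl)chromane | COc1ccc([C@@H]2C[C@H](OC)c3c(OCC=C)cc(OC)c(CC=C(C)C)c3O2)cc1OCC=C
A2 | alternative 1 | 3-(allyloxy)-2-(dimethoxymethyl)-5-methoxy-6-(3-methylbut-2-en-1-yl)phenol | COC(OC)c1c(OCC=C)cc(OC)c(CC=C(C)C)c1O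
A3 | alternative 1 | 2-(allyloxy)-1-methoxy-4-vinylbenzene | COc1ccc(C=C)cc1OCC=C
A4 | alternative 2 | (2S)-7-methoxy-2-[4-methoxy-3-(triisopropylsilyloxy)phenyl]-8-(3-methylbut-2-en-1-yl)-5-(triisopropylsilyloxy)chroman-4-one | COc1ccc([C@@H]2CC(=O)c3c(O[Si](C(C)C)(C(C)C)C(C)C)cc(OC)c(CC=C(C)C)c3O2)cc1O[Si](C(C)C)(C(C)C)C(C)C
A5 | alternative 2 | 2-diazo-1-[4-methoxy-2-{[4-methoxy-3-(triisopropylsilyloxy)phenyl]methoxy}-3-(3-methylbut-2-en-1-yl)-6-(triisopropylsilyloxy)phenyl]ethanone | COc1ccc(COc2c(CC=C(C)C)c(OC)cc(O[Si](C(C)C)(C(C)C)C(C)C)c2C(=O)C=[N+]=[N-])cc1O[Si](C(C)C)(C(C)C)C(C)C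
A6 | alternative 3 | (2S,4S)-7-methoxy-5-(methoxymethoxy)-2-[4-methoxy-3-(methoxymethoxy)phenyl]-8-(3-methylbut-2-en-1-yl)chroman-4-ol | COc1ccc([C@@H]2C[C@H](O)c3c(OCOC)cc(OC)c(CC=C(C)C)c3O2)cc1OCOC
A7 | alternative 3 | (1S,3S)-1-[2-bromo-4-methoxy-6-(methoxymethoxy)-3-(3-methylbut-2-en-1-yl)phenyl]-3-[4-methoxy-3-(methoxymethoxy)phenyl]propane-1,3-diol | COc1ccc([C@@H](O)C[C@H](O)c2c(OCOC)cc(OC)c(CC=C(C)C)c2Br)cc1OCOC
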